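**Retrosynthetic overview**

1. The target is a hydroquinone-fused bicyclo[3.2.1]octene (five-membered ring B, methylcyclohexene ring C, one-carbon bridge C-pre). The ene-dione ring A sits on the bond between the prenyl-bearing quaternary carbon C-pre and the arene-bearing quaternary carbon C-ar; C-bn is the benzylic CH.
2. Feature used: in ring C, C-pre is bonded to C-bn and C-ar to the alkene CH (C7). Ring C is therefore the (4+2) adduct of a 1-aryl-3-methyl-4-silyl diene and the C-pre=C-ar bond of a 2-prenylcyclohexenone (ring A); the silyl group on C7 later shifts the alkene from C5=C6 to C6=C7.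
3. Endgame disconnections: hydroquinone ⇐ quinone ⇐ dimethyl ether; ene-dione ⇐ 4-hydroxy ketone; C6=C7 ⇐ allylsilane; ring B ⇐ palladium-catalysed arylation of the C4 enolate at C-ar by the ortho bromide.
4. Precursors: the dienophile from 4-methoxyphenol (ortho-prenylation, PhI(OAc)2/MeOH, half-hydrogenation); the diene from 2-bromo-1,4-dimethoxybenzene (formylation, iodo-olefination, Suzuki coupling with a β-boryl vinylsilane of fixed geometry).
5. Ring order: ring A and the arene are carried in, ring C is formed in the Diels–Alder step, ring B is closed last.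

Key step: step 8

Labels: ring A = C-pre–C1–C2–C3–C4–C-ar (C1 and C4 are the carbonyl carbons of the target); ring C = C-pre–C-bn–C5–C6(CH3)–C7–C-ar; ring B = C-pre, C-bn, the two adjacent arene carbons and C-ar.

Choice of the catalyst: the oxazaborolidinium ion is used as the antipode that exposes the enone face leading to the drawn enantiomer.

Assumption on C1: the carbinol carbon C1 created in step 9 is not controlled, and compounds 15 to 20 are carried as C1 epimers (centre left open in the SMILES), because step 13 oxidises it again.

**Route**

Step 1
Reactants: 1 4-methoxyphenol; 2 prenyl bromide (1-bromo-3-methylbut-2-ene)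
Product: 4 4-methoxy-2-(3-methylbut-2-en-1-yl)phenol, via sodium 4-methoxyphenoxide 3 (not isolated)
Conditions: NaH, PhMe, 0 °C; then 2, rt
Reagents that add atoms: none
Why: ortho-selective C-alkylation of a phenoxide: in a non-polar solvent the sodium ion pair is alkylated at the ortho carbon by SN2 attack on the allylic bromide and tautomerisation restores the phenol, the O-prenyl ether and diprenylated by-products being removed by chromatography.

Step 2
Reactants: 4 4-methoxy-2-(3-methylbut-2-en-1-yl)phenol
Product: 5 4,4-dimethoxy-2-(3-methylbut-2-en-1-yl)cyclohexa-2,5-dien-1-one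
Conditions: PhI(OAc)2, MeOH, 0 °C
Reagents that add atoms: methanol, CO
Why: oxidative dearomatisation of a para-methoxyphenol with PhI(OAc)2: methanol captures the oxidised phenol at the para carbon, which should give the quinone monoketal with the ketal at the former methoxy carbon.

Step 3
Reactants: 5 4,4-dimethoxy-2-(3-methylbut-2-en-1-yl)cyclohexa-2,5-dien-1-one
Product: 6 4,4-dimethoxy-2-(3-methylbut-2-en-1-yl)cyclohex-2-en-1-one
Conditions: H2 (1 atm, one equivalent taken up), RhCl(PPh3)3 (5 mol %), PhMe, rt
Reagents that add atoms: none
Why: homogeneous hydrogenation with RhCl(PPh3)3 discriminates by alkene substitution, so the cis-disubstituted enone double bond should be saturated ahead of the trisubstituted prenyl-bearing enone double bond and the side-chain alkene, as in the known reduction of 1,4-dien-3-ones to 4-en-3-ones.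

Step 4
Reactants: 7 trimethyl(prop-1-yn-1-yl)silane
Product: 8 trimethyl[(Z)-2-(4,4,5,5-tetramethyl-1,3,2-dioxaborolan-2-yl)prop-1-en-1-yl]silane
Conditions: B2pin2, CuCl (3 mol %), Xantphos (3 mol %), NaOtBu (6 mol %), MeOH (2 equiv), THF, rt
Reagents that add atoms: bis(pinacolato)diboron, CC1(C)OB(OC1(C)C)B1OC(C)(C)C(C)(C)O1
Why: copper-catalysed formal hydroboration (borylcupration, then protonation by methanol): the boryl–copper species adds syn with copper on the silicon-bearing carbon and boron on the methyl-bearing carbon, which fixes boron trans to silicon.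

Step 5
Reactants: 9 2-bromo-1,4-dimethoxybenzene
Product: 11 2-bromo-3,6-dimethoxybenzaldehyde, via 2-bromo-3,6-dimethoxyphenyllithium 10 (not isolated)
Conditions: LiN(iPr)2, THF, −78 °C; then DMF, −78 → 0 °C; 1 M HCl
Reagents that add atoms: N,N-dimethylformamide, CN(C)C=O
Why: directed ortho-metalation: the amide base removes the proton flanked by bromine and methoxy without halogen–lithium exchange, and the aryllithium, kept cold to avoid aryne formation, is formylated by DMF.

Step 6
Reactants: 11 2-bromo-3,6-dimethoxybenzaldehyde
Product: 12 2-bromo-3-[(E)-2-iodoethenyl]-1,4-dimethoxybenzene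
Conditions: CrCl2 (6 equiv), CHI3 (2 equiv), THF, 0 °C → rt
Reagents that add atoms: iodoform, IC(I)I
Why: Takai olefination: the geminal dichromium species from iodoform adds to the aldehyde and eliminates to the E vinyl iodide, and the aryl bromide is inert to divalent chromium in the absence of a nickel co-catalyst.

Step 7
Reactants: 12 2-bromo-3-[(E)-2-iodoethenyl]-1,4-dimethoxybenzene; 8 trimethyl[(Z)-2-(4,4,5,5-tetramethyl-1,3,2-dioxaborolan-2-yl)prop-1-en-1-yl]silane
Product: 13 (1E,3E)-1-(2-bromo-3,6-dimethoxyphenyl)-3-methyl-4-(trimethylsilyl)buta-1,3-diene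
Conditions: PdCl2(dppf) (5 mol %), Cs2CO3, THF/H2O, 45 °C
Reagents that add atoms: none
Why: Suzuki–Miyaura coupling: zerovalent palladium inserts into the vinyl C–I bond far faster than into the di-ortho-substituted aryl C–Br bond, and both alkenyl partners couple with retention, which should give the (1E,3E) diene with silicon on the outside.

Step 8
Reactants: 6 4,4-dimethoxy-2-(3-methylbut-2-en-1-yl)cyclohex-2-en-1-one; 13 (1E,3E)-1-(2-bromo-3,6-dimethoxyphenyl)-3-methyl-4-(trimethylsilyl)buta-1,3-diene
Product: 14 endo Diels–Alder adduct (rings A and C cis-fused; C1 ketone; C4 dimethyl ketal; C5=C6 alkene; SiMe3 on C7; 2-bromo-3,6-dimethoxyphenyl on C-bn; aryl, C1, C4 and SiMe3 on one face of ring C)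
Conditions: tetrahydro-1-(2-methylphenyl)-3,3-diphenyl-1H,3H-pyrrolo[1,2-c][1,3,2]oxazaborole (20 mol %, enantiomer giving 14 as drawn), HNTf2 (18 mol %), CH2Cl2, −78 → −20 °C
Reagents that add atoms: none
Why: The cationic boron Lewis acid binds the C1 carbonyl of 6 and lowers the enone LUMO, and 13 adds across the C-pre=C-ar bond in a concerted, asynchronous endo (4+2) cycloaddition; the closest known reaction type is the Lewis acid catalysed Diels–Alder reaction of 2-alkylcyclohex-2-enones and quinone monoketals, including its oxazaborolidinium-catalysed enantioselective form. Ring C closes by intermolecular (4+2) cycloaddition, the C-pre–C-bn and C-ar–C7 bonds forming suprafacially on both partners. For C-pre and C-bn the relative configuration follows from the E aryl terminus and the endo position of the carbonyl (aryl cis to C1), and the absolute configuration from the enone face left open by the chiral catalyst. At C-ar the cis addition puts H cis to prenyl (this centre is replaced through an enolate in step 11), and at C7 the E vinylsilane puts SiMe3 cis to the aryl group (removed in step 12). The step needs the regiochemistry in which the silyl-bearing terminus meets the β-carbon C-ar, secured because the 1-aryl and 3-methyl donors both place the largest HOMO coefficient on that terminus, and it needs site selectivity for the C-pre=C-ar bond, which is the only electron-poor alkene left after step 3. Slightly less HNTf2 than oxazaborolidine is used so that no free acid protodesilylates the diene or ionises the ketal.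

Step 9
Reactants: 14 endo Diels–Alder adduct
Product: 16 C1-hydroxy C4-ketone (C1 epimers; rings A and C cis-fused; SiMe3 on C7; aryl bromide intact), via C1 carbinol dimethyl ketal 15 (not isolated)
Conditions: NaBH4, MeOH/THF, 0 °C → rt; then 1 M HCl, rt
Reagents that add atoms: water, O
Why: hydride reduction of the hindered C1 ketone and acid hydrolysis of the dimethyl ketal in the same flask; with C1 at the alcohol level C2 can no longer form an enolate (from which the aryl bromide could close a six-membered ring), so C4 is the only carbonyl left for step 11, and the uncontrolled carbinol centre is removed in step 13.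

Step 10
Reactants: 16 C1-hydroxy C4-ketone
Product: 17 C1 triethylsilyl ether of 16
Conditions: TESOTf, 2,6-lutidine, CH2Cl2, −78 °C
Reagents that add atoms: triethylsilyl trifluoromethanesulfonate, CC[Si](CC)(CC)OS(=O)(=O)C(F)(F)F
Why: silylation of the secondary alcohol with a silyl triflate and a hindered pyridine base at low temperature, where the ketone is not enolised; the ether keeps an alkoxide from binding palladium (β-hydride loss or C–O coupling) in step 11.

Step 11
Reactants: 17 C1 triethylsilyl ether of 16
Product: 18 ring B closed tetracycle (C-ar bonded to the arene carbon that carried bromine; SiMe3 on C7; C5=C6; C4 ketone; C1 OSiEt3)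
Conditions: Pd2(dba)3 (5 mol %), XPhos (12 mol %), K3PO4, PhMe, 100 °C
Reagents that add atoms: none
Why: intramolecular palladium-catalysed α-arylation of a ketone: zerovalent palladium inserts into the aryl C–Br bond, the C4 enolate formed toward C-ar replaces bromide on palladium, and reductive elimination forms the C-ar–aryl bond and the five-membered ring B; the aryl group is tethered to C-bn and reaches the planar enolate carbon only from its own face, so the configuration at C-ar is dictated by C-bn and C-pre (C4 ends trans to C1), while the C3 enolate would need a seven-membered ring.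

Step 12
Reactants: 18 ring B closed tetracycle
Product: 20 C1-hydroxy C4-ketone with the C6=C7 alkene (C5 is CH2; C1 epimers), via protodesilylated triethylsilyl ether 19 (not isolated)
Conditions: CF3CO2H, CH2Cl2, 0 °C; then MeOH/H2O, rt
Reagents that add atoms: none
Why: SE2′ protodesilylation of the allylsilane: protonation at C5 gives a tertiary cation at C6 that is stabilised by the β-silicon and loses the silyl group, so the alkene lands at C6=C7 next to C-ar; the allylsilane is far more nucleophilic than the prenyl alkene, aqueous methanol then cleaves the triethylsilyl ether, and no stereocentre is formed.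

Step 13
Reactants: 20 C1-hydroxy C4-ketone with the C6=C7 alkene
Product: 22 O,O′-dimethyl ether of the target (ring A ene-dione), via saturated 1,4-dione 21 (not isolated)
Conditions: IBX (4 equiv), DMSO, rt; then 70 °C
Reagents that add atoms: none
Why: IBX oxidises the secondary alcohol to the C1 ketone at room temperature and on warming dehydrogenates the 1,4-dione through its enol; C-pre and C-ar are quaternary, so enolisation is possible only toward C2 and C3 and both directions give the same C2=C3 ene-dione.

Step 14
Reactants: 22 O,O′-dimethyl ether of the target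
Product: 23 benzoquinone corresponding to the target
Conditions: (NH4)2Ce(NO3)6, MeCN/H2O, 0 °C
Reagents that add atoms: water, O
Why: oxidative demethylation of a 1,4-dimethoxyarene by tetravalent cerium: two one-electron oxidations and addition of water release methanol and give the para-quinone, while the ene-dione and the trisubstituted alkenes are too electron-poor or too slow to compete.

Step 15
Reactants: 23 benzoquinone corresponding to the target
Product: 24 CNP0513322.1 (target)
Conditions: Na2S2O4 (1 equiv), EtOAc/H2O, rt, short contact
Reagents that add atoms: none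
Why: dithionite reduction of the benzoquinone to the hydroquinone is driven by aromatisation, so the non-aromatic ene-dione of ring A should remain untouched; no stereocentre is affected and the product is the target.

**Compound list**

1 | 4-methoxyphenol | COc1ccc(O)cc1 | starting material
2 | prenyl bromide (1-bromo-3-methylbut-2-ene) | CC(C)=CCBr | starting material
3 | sodium 4-methoxyphenoxide | [Na+].[O-]c1ccc(OC)cc1 | intermediate (not isolated)
4 | 4-methoxy-2-(3-methylbut-2-en-1-yl)phenol | COc1ccc(O)c(CC=C(C)C)c1 | intermediate
5 | 4,4-dimethoxy-2-(3-methylbut-2-en-1-yl)cyclohexa-2,5-dien-1-one | CC(C)=CCC1=CC(OC)(OC)C=CC1=O | intermediate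
6 | 4,4-dimethoxy-2-(3-methylbut-2-en-1-yl)cyclohex-2-en-1-one (dienophile) | CC(C)=CCC1=CC(OC)(OC)CCC1=O | intermediate
7 | trimethyl(prop-1-yn-1-yl)silane | CC#C[Si](C)(C)C | starting material
8 | trimethyl[(Z)-2-(4,4,5,5-tetramethyl-1,3,2-dioxaborolan-2-yl)prop-1-en-1-yl]silane | C[Si](C)(C)/C=C(\C)B1OC(C)(C)C(C)(C)O1 | intermediate
9 | 2-bromo-1,4-dimethoxybenzene | COc1ccc(OC)c(Br)c1 | starting material
10 | (2-bromo-3,6-dimethoxyphenyl)lithium | [Li]c1c(Br)c(OC)ccc1OC | intermediate (not isolated)
11 | 2-bromo-3,6-dimethoxybenzaldehyde | COc1ccc(OC)c(Br)c1C=O | intermediate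
12 | 2-bromo-3-[(E)-2-iodoethenyl]-1,4-dimethoxybenzene | COc1ccc(OC)c(Br)c1/C=C/I | intermediate
13 | (1E,3E)-1-(2-bromo-3,6-dimethoxyphenyl)-3-methyl-4-(trimethylsilyl)buta-1,3-diene (diene) | COc1ccc(OC)c(Br)c1/C=C/C(C)=C/[Si](C)(C)C | intermediate
14 | endo Diels–Alder adduct: cis-fused rings A and C, C1 ketone, C4 dimethyl ketal, C5=C6, SiMe3 on C7, aryl on C-bn cis to C1 | CC(C)=CC[C@@]12C(=O)CCC(OC)(OC)[C@@H]1[C@H]([Si](C)(C)C)C(C)=C[C@@H]2c1c(Br)c(OC)ccc1OC | intermediate
15 | C1 carbinol of 14 with the dimethyl ketal intact (C1 epimers) | CC(C)=CC[C@@]12C(O)CCC(OC)(OC)[C@@H]1[C@H]([Si](C)(C)C)C(C)=C[C@@H]2c1c(Br)c(OC)ccc1OC | intermediate (not isolated)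
16 | C1-hydroxy C4-ketone (C1 epimers) | CC(C)=CC[C@@]12C(O)CCC(=O)[C@@H]1[C@H]([Si](C)(C)C)C(C)=C[C@@H]2c1c(Br)c(OC)ccc1OC | intermediate
17 | C1 triethylsilyl ether of 16 (C1 epimers) | CC(C)=CC[C@@]12C(O[Si](CC)(CC)CC)CCC(=O)[C@@H]1[C@H]([Si](C)(C)C)C(C)=C[C@@H]2c1c(Br)c(OC)ccc1OC | intermediate
18 | ring B closed tetracycle: C-ar–aryl bond formed, SiMe3 on C7 on the arene side, C5=C6, C4 ketone, C1 OSiEt3 (C1 epimers) | CC(C)=CC[C@@]12C(O[Si](CC)(CC)CC)CCC(=O)[C@@]13[C@H]([Si](C)(C)C)C(C)=C[C@@H]2c1c(OC)ccc(OC)c13 | intermediate
19 | protodesilylated triethylsilyl ether: C6=C7 alkene, C5 CH2 (C1 epimers) | CC(C)=CC[C@@]12C(O[Si](CC)(CC)CC)CCC(=O)[C@@]13C=C(C)C[C@@H]2c1c(OC)ccc(OC)c13 | intermediate (not isolated)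
20 | C1-hydroxy C4-ketone with the C6=C7 alkene (C1 epimers) | CC(C)=CC[C@@]12C(O)CCC(=O)[C@@]13C=C(C)C[C@@H]2c1c(OC)ccc(OC)c13 | intermediate
21 | saturated 1,4-dione (C1 and C4 ketones) | CC(C)=CC[C@@]12C(=O)CCC(=O)[C@@]13C=C(C)C[C@@H]2c1c(OC)ccc(OC)c13 | intermediate (not isolated)
22 | O,O′-dimethyl ether of the target (ring A ene-dione) | CC(C)=CC[C@@]12C(=O)C=CC(=O)[C@@]13C=C(C)C[C@@H]2c1c(OC)ccc(OC)c13 | intermediate
23 | benzoquinone corresponding to the target | CC(C)=CC[C@@]12C(=O)C=CC(=O)[C@@]13C=C(C)C[C@@H]2C1=C3C(=O)C=CC1=O | intermediate
24 | CNP0513322.1 | CC(C)=CC[C@@]12C(=O)C=CC(=O)[C@@]13C=C(C)C[C@@H]2c1c(O)ccc(O)c13 | target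

**Step count and risks**

Total step count: 15. Longest linear sequence: 11 steps (steps 5 to 15 from 9; the arm from 1 through steps 1 to 3 and 8 to 15 is equally long).

Steps most likely to fail:

Step 8. The cycloaddition may stall because both reacting carbons of the dienophile are hindered (prenyl on the α-carbon, ketal carbon next to the β-carbon) and the nucleophilic diene terminus carries silicon. The Lewis acid may instead ionise the ketal, with loss of methanol and aromatisation. Facial discrimination may also be weak because the enone has no α-hydrogen to organise its binding to the catalyst. The fallback replaces catalyst control by an auxiliary in the ketal; it sets out from 6 (with 13) and comes back at 16. Compound 6 is transketalised with threo-2,3-bis(trimethylsilyloxy)butane (in the antipode that leads to 16 as drawn) and catalytic TMSOTf (CH2Cl2, −78 °C) to trans-2,3-dimethyl-7-(3-methylbut-2-en-1-yl)-1,4-dioxaspiro[4.5]dec-6-en-8-one F1. Cycloaddition with 13 under EtAlCl2 (CH2Cl2, −78 → −30 °C) should give the endo adduct bearing the chiral dioxolane F2, the dioxolane methyl group next to the β-carbon choosing the face; the diastereomers are separable. NaBH4 then gives the C1 carbinol dioxolane F3, and 2 M HCl in THF removes the diol to deliver 16.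

Step 11. Reductive elimination at the tertiary enolate carbon, which is flanked by the quaternary C-pre and the silyl-bearing C7, may be slow. Hydrodebromination, β-hydride loss from the palladium enolate or attack through the less hindered methylene enolate could then take over. The fallback forms the same bond by a radical-chain mechanism without a metal; it sets out from 17 and comes back at 18. Photostimulated SRN1 cyclisation (KOtBu, liquid NH3, hν, −33 °C) has the C4 enolate transfer an electron to the aryl bromide; bromide is lost and the aryl radical couples with the adjacent enolate carbon C-ar. The alkene next to C-bn is placed only for 4-exo or 5-endo attack, so radical addition to it should not compete. No new compound is made on the way.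

Step 3. Hydrogenation may not distinguish well enough between the two enone double bonds, or may continue into the remaining enone or the prenyl alkene. The fallback uses polarity instead of alkene substitution; it sets out from 5 and comes back at 6. PhSeH with catalytic Et3N (CH2Cl2, 0 °C) should add in 1,4-fashion only to the enone that lacks an α-substituent, giving 4,4-dimethoxy-2-(3-methylbut-2-en-1-yl)-5-(phenylselanyl)cyclohex-2-en-1-one F4 (racemic). Bu3SnH with AIBN (PhMe, 80 °C) then replaces selenium by hydrogen.

Further compounds
F1 | step 8 | trans-2,3-dimethyl-7-(3-methylbut-2-en-1-yl)-1,4-dioxaspiro[4.5]dec-6-en-8-one (one enantiomer; dioxolane stereocentres left unspecified in the SMILES of F1 to F3) | CC(C)=CCC1=CC2(CCC1=O)OC(C)C(C)O2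
F2 | step 8 | endo Diels–Alder adduct of F1 and 13 (as 14, with the threo-butane-2,3-diyl ketal at C4) | CC(C)=CC[C@@]12C(=O)CCC3(OC(C)C(C)O3)[C@@H]1[C@H]([Si](C)(C)C)C(C)=C[C@@H]2c1c(Br)c(OC)ccc1OC
F3 | step 8 | C1 carbinol of F2 (C1 epimers) | CC(C)=CC[C@@]12C(O)CCC3(OC(C)C(C)O3)[C@@H]1[C@H]([Si](C)(C)C)C(C)=C[C@@H]2c1c(Br)c(OC)ccc1OC
F0 | step 11 | none | none
F4 | step 3 | 4,4-dimethoxy-2-(3-methylbut-2-en-1-yl)-5-(phenylselanyl)cyclohex-2-en-1-one (racemic) | CC(C)=CCC1=CC(OC)(OC)C([Se]c2ccccc2)CC1=O
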